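**Plan**
- Retrosynthesis: after removal of two silyl and two benzyl groups, ring A of the isoflavone is cut at C4a–C5, C5–C6, C7–C8 and C8–C8a. This leaves a 5-aryl-2-(diazoacetyl)-4-pyranone (rings B and C) and a 1-siloxyalkyne carrying the side chain.
- Enabling feature: ring A bears oxygen at C5, C7 and C8a (O1), with the alkyl chain at C6 between two oxygens. This is the pattern written by a ketene carbon (C5), an ynol ether (C6, C7), a diazo carbon (C8) and the C2=C3 bond of a γ-pyranone (C8a=C4a).
- Forward: ring B is joined to the pyranone of kojic acid by Suzuki coupling, and the CH2OH group is taken to the diazoacetyl group. The siloxyalkyne is made separately from hex-5-yn-2-one.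
- Ring A is then grown on ring C in one operation; desilylation and hydrogenolysis finish the route.
- Stereochemistry: the target is achiral, so no stereocentre has to be set.

Key step: step 8

Remark: ring A atoms are given in isoflavone numbering (O1, C2–C8a; ring B primed). Diazomethane is used as an ethereal solution made beforehand from Diazald, and hex-5-yn-2-one is assumed to be purchasable.

**Route**

Step 1
Reactants: 1 kojic acid [5-hydroxy-2-(hydroxymethyl)-4H-pyran-4-one]
Product: 2 6-(hydroxymethyl)-4-oxo-4H-pyran-3-yl trifluoromethanesulfonate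
Conditions: PhNTf2 (1.05 equiv), Et3N, DMF, 0 °C to rt
Reagents that add atoms: N-phenylbis(trifluoromethanesulfonimide), O=S(=O)(N(c1ccccc1)S(=O)(=O)C(F)(F)F)C(F)(F)F
Why: Chemoselective O-triflation: Et3N deprotonates the acidic enolic 5-OH (pKa about 8) and the mild triflyl donor PhNTf2 sulfonylates that oxygen, while the neutral primary alcohol is not expected to react.

Step 2
Reactants: 2 6-(hydroxymethyl)-4-oxo-4H-pyran-3-yl trifluoromethanesulfonate; 3 2,4-bis(benzyloxy)phenylboronic acid
Product: 4 5-[2,4-bis(benzyloxy)phenyl]-2-(hydroxymethyl)-4H-pyran-4-one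
Conditions: Pd(PPh3)4 (5 mol %), K3PO4, 1,4-dioxane/H2O (10:1), 80 °C
Reagents that add atoms: none
Why: Suzuki–Miyaura coupling, in which the electron-poor enol triflate adds oxidatively to zerovalent palladium and the phosphate-activated arylboronic acid transmetalates, the free primary alcohol being a spectator.

Step 3
Reactants: 4 5-[2,4-bis(benzyloxy)phenyl]-2-(hydroxymethyl)-4H-pyran-4-one
Product: 5 5-[2,4-bis(benzyloxy)phenyl]-4-oxo-4H-pyran-2-carboxylic acid
Conditions: TEMPO (20 mol %), PhI(OAc)2 (2.2 equiv), MeCN/H2O (1:1), rt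
Reagents that add atoms: water, O
Why: Oxoammonium (TEMPO/PhI(OAc)2) oxidation of the primary alcohol through the aldehyde hydrate to the acid, under near-neutral metal-free conditions that benzyl ethers and the pyranone should tolerate.

Step 4
Reactants: 5 5-[2,4-bis(benzyloxy)phenyl]-4-oxo-4H-pyran-2-carboxylic acid
Product: 7 5-[2,4-bis(benzyloxy)phenyl]-2-(diazoacetyl)-4H-pyran-4-one, via acid chloride 6 (not isolated)
Conditions: (COCl)2, cat. DMF, CH2Cl2, 0 °C to rt, evaporate; then CH2N2 (3 equiv), Et2O/THF, 0 °C, dark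
Reagents that add atoms: oxalyl chloride, O=C(Cl)C(=O)Cl (chlorine of 6); diazomethane, C=[N+]=[N-]
Why: Acylation of diazomethane by an acid chloride (first stage of the Arndt–Eistert sequence), the diazomethane carbon attacking the acyl carbon and a second equivalent removing HCl as chloromethane, as is routine for aroyl and heteroaroyl chlorides.

Step 5
Reactants: 8 hex-5-yn-2-one
Product: 9 2-methylhex-5-yn-2-ol
Conditions: MeMgBr (1.3 equiv), THF, −78 °C to 0 °C; aq. NH4Cl
Reagents that add atoms: methylmagnesium bromide, C[Mg]Br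
Why: Grignard 1,2-addition to the methyl ketone, which at low temperature outpaces deprotonation of the terminal alkyne, any acetylide being reprotonated on work-up.

Step 6
Reactants: 9 2-methylhex-5-yn-2-ol
Product: 10 triethyl[(2-methylhex-5-yn-2-yl)oxy]silane
Conditions: TESOTf (1.2 equiv), 2,6-lutidine, CH2Cl2, −78 °C to 0 °C
Reagents that add atoms: triethylsilyl trifluoromethanesulfonate, CC[Si](CC)(CC)OS(=O)(=O)C(F)(F)F
Why: Standard silyl triflate/hindered base silylation of a tertiary alcohol, giving an ether that is inert to organolithiums, light and heat yet labile to fluoride.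

Step 7
Reactants: 10 triethyl[(2-methylhex-5-yn-2-yl)oxy]silane
Product: 13 5-methyl-5-(triethylsilyloxy)-1-(triisopropylsilyloxy)hex-1-yne, via lithium acetylide 11 (not isolated), via lithium ynolate 12 (not isolated)
Conditions: n-BuLi, THF, −78 °C; LiOOt-Bu (from t-BuOOH and LiHMDS, THF, −78 °C), −78 °C to 0 °C; TIPSOTf, −78 °C to 0 °C; rapid filtration through Et3N-deactivated silica
Reagents that add atoms: n-butyllithium, [Li]CCCC (lithium of 11); tert-butyl hydroperoxide, CC(C)(C)OO (used as its lithium salt, oxygen of 12 and 13); triisopropylsilyl trifluoromethanesulfonate, CC(C)[Si](OS(=O)(=O)C(F)(F)F)(C(C)C)C(C)C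
Why: Electrophilic oxygen transfer from lithium tert-butyl peroxide to the lithium acetylide (acetylide oxidation to an ynolate, with loss of tert-butoxide), followed by O-silylation with the bulky silyl triflate, which favours the siloxyalkyne over the C-silylated ketene.

Step 8
Reactants: 7 5-[2,4-bis(benzyloxy)phenyl]-2-(diazoacetyl)-4H-pyran-4-one; 13 5-methyl-5-(triethylsilyloxy)-1-(triisopropylsilyloxy)hex-1-yne (1.5 equiv)
Product: 18 3-[2,4-bis(benzyloxy)phenyl]-5-hydroxy-6-[3-methyl-3-(triethylsilyloxy)butyl]-7-(triisopropylsilyloxy)-4H-chromen-4-one, via pyranonylketene 14 (not isolated), via cyclobutenone 15 (not isolated), via dienylketene 16 (not isolated), via 4a-H dienone 17 (not isolated)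
Conditions: hν (365 nm, Pyrex), degassed ClCH2CH2Cl, rt, until 7 is consumed; then 80 °C in the dark
Reagents that add atoms: none
Why: This is a Danheiser benzannulation in its photo-Wolff form: light expels N2 from 7 and the pyranonyl group shifts from the carbonyl carbon to the former diazo carbon (making C8–C8a) to give ketene 14, whose carbonyl carbon is attacked by the nucleophilic alkyl-bearing carbon of ynol ether 13 in a regiospecific [2+2] cycloaddition (C5–C6 and C7–C8) that gives cyclobutenone 15. On heating, 15 opens by a reversible four-electron electrocyclic process to dienylketene 16, whose ketene carbon closes ring A onto pyranone C3 (the future C4a) by a thermal six-electron disrotatory electrocyclisation (C4a–C5) to dienone 17, and enolisation of the doubly activated C4a–H gives the C5 phenol, hydrogen-bonded to the C4 carbonyl and therefore a poor trap for residual ketene. The closest known reactions are the benzannulations of aryl, furyl, thienyl and pyrrolyl diazomethyl ketones with triisopropylsilyloxyalkynes, and the C2=C3 bond of the pyranone, a weakly aromatic vinylogous ester double bond, should take part at least as readily. No stereocentre remains in the product, since C4 of 15 and C4a of 17 are transient and are erased. The selectivities needed are regiochemical and photochemical: the ynol ether polarisation puts the side chain at C6 between the two oxygens, C3 is the only pyranone carbon within reach of the ketene so that no 8-alkyl isomer can form, and irradiation at 365 nm, stopped once 7 is gone, addresses the diazo ketone band while sparing the pyranone and the isoflavone, which should form mainly in the dark heating stage.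

Step 9
Reactants: 18 3-[2,4-bis(benzyloxy)phenyl]-5-hydroxy-6-[3-methyl-3-(triethylsilyloxy)butyl]-7-(triisopropylsilyloxy)-4H-chromen-4-one
Product: 19 3-[2,4-bis(benzyloxy)phenyl]-5,7-dihydroxy-6-(3-hydroxy-3-methylbutyl)-4H-chromen-4-one
Conditions: TBAF (3 equiv), THF, 0 °C to rt; AcOH quench
Reagents that add atoms: none
Why: Fluoride-driven desilylation (Si–F bond formation) of the aryl triisopropylsilyl ether and the tertiary triethylsilyl ether, to which benzyl ethers and the chromone are inert at room temperature.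

Step 10
Reactants: 19 3-[2,4-bis(benzyloxy)phenyl]-5,7-dihydroxy-6-(3-hydroxy-3-methylbutyl)-4H-chromen-4-one
Product: 20 luteone hydrate [3-(2,4-dihydroxyphenyl)-5,7-dihydroxy-6-(3-hydroxy-3-methylbutyl)-4H-chromen-4-one]
Conditions: H2 (1 atm), 10% Pd/C, EtOAc/MeOH, rt, stopped at full debenzylation
Reagents that add atoms: none
Why: Catalytic hydrogenolysis of the two aryl benzyl ethers over Pd/C, a standard isoflavone deprotection under which the chromone C2=C3 bond, the phenols and the tertiary alcohol should survive at atmospheric pressure.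

**Compound list**
1 | kojic acid, 5-hydroxy-2-(hydroxymethyl)-4H-pyran-4-one | OCc1cc(=O)c(O)co1 | starting material
2 | 6-(hydroxymethyl)-4-oxo-4H-pyran-3-yl trifluoromethanesulfonate | OCc1cc(=O)c(OS(=O)(=O)C(F)(F)F)co1 | intermediate
3 | 2,4-bis(benzyloxy)phenylboronic acid | OB(O)c1ccc(OCc2ccccc2)cc1OCc1ccccc1 | starting material
4 | 5-[2,4-bis(benzyloxy)phenyl]-2-(hydroxymethyl)-4H-pyran-4-one | OCc1cc(=O)c(-c2ccc(OCc3ccccc3)cc2OCc2ccccc2)co1 | intermediate
5 | 5-[2,4-bis(benzyloxy)phenyl]-4-oxo-4H-pyran-2-carboxylic acid | OC(=O)c1cc(=O)c(-c2ccc(OCc3ccccc3)cc2OCc2ccccc2)co1 | intermediate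
6 | 5-[2,4-bis(benzyloxy)phenyl]-4-oxo-4H-pyran-2-carbonyl chloride (formed in the flask) | ClC(=O)c1cc(=O)c(-c2ccc(OCc3ccccc3)cc2OCc2ccccc2)co1 | intermediate
7 | 5-[2,4-bis(benzyloxy)phenyl]-2-(diazoacetyl)-4H-pyran-4-one | [N-]=[N+]=CC(=O)c1cc(=O)c(-c2ccc(OCc3ccccc3)cc2OCc2ccccc2)co1 | intermediate
8 | hex-5-yn-2-one | CC(=O)CCC#C | starting material
9 | 2-methylhex-5-yn-2-ol | CC(C)(O)CCC#C | intermediate
10 | triethyl[(2-methylhex-5-yn-2-yl)oxy]silane | CC(C)(CCC#C)O[Si](CC)(CC)CC | intermediate
11 | [5-methyl-5-(triethylsilyloxy)hex-1-yn-1-yl]lithium (formed in the flask) | [Li]C#CCCC(C)(C)O[Si](CC)(CC)CC | intermediate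
12 | lithium 5-methyl-5-(triethylsilyloxy)hex-1-yn-1-olate (formed in the flask) | [Li]OC#CCCC(C)(C)O[Si](CC)(CC)CC | intermediate
13 | 5-methyl-5-(triethylsilyloxy)-1-(triisopropylsilyloxy)hex-1-yne | CC(C)(CCC#CO[Si](C(C)C)(C(C)C)C(C)C)O[Si](CC)(CC)CC | intermediate
14 | {5-[2,4-bis(benzyloxy)phenyl]-4-oxo-4H-pyran-2-yl}ketene (formed in the flask) | O=C=Cc1cc(=O)c(-c2ccc(OCc3ccccc3)cc2OCc2ccccc2)co1 | intermediate
15 | 4-{5-[2,4-bis(benzyloxy)phenyl]-4-oxo-4H-pyran-2-yl}-2-[3-methyl-3-(triethylsilyloxy)butyl]-3-(triisopropylsilyloxy)cyclobut-2-en-1-one, racemic at C4 (formed in the flask) | O=C1C(CCC(C)(C)O[Si](CC)(CC)CC)=C(O[Si](C(C)C)(C(C)C)C(C)C)C1c1cc(=O)c(-c2ccc(OCc3ccccc3)cc2OCc2ccccc2)co1 | intermediate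
16 | 4-{5-[2,4-bis(benzyloxy)phenyl]-4-oxo-4H-pyran-2-yl}-2-[3-methyl-3-(triethylsilyloxy)butyl]-3-(triisopropylsilyloxy)buta-1,3-dien-1-one, pyranonyl group cis to the ketene-bearing carbon (formed in the flask) | O=C=C(CCC(C)(C)O[Si](CC)(CC)CC)/C(O[Si](C(C)C)(C(C)C)C(C)C)=C\c1cc(=O)c(-c2ccc(OCc3ccccc3)cc2OCc2ccccc2)co1 | intermediate
17 | 3-[2,4-bis(benzyloxy)phenyl]-6-[3-methyl-3-(triethylsilyloxy)butyl]-7-(triisopropylsilyloxy)-4aH-chromene-4,5-dione, the 4a-H keto tautomer of 18 (formed in the flask) | O=C1C(CCC(C)(C)O[Si](CC)(CC)CC)=C(O[Si](C(C)C)(C(C)C)C(C)C)C=C2OC=C(c3ccc(OCc4ccccc4)cc3OCc3ccccc3)C(=O)C12 | intermediate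
18 | 3-[2,4-bis(benzyloxy)phenyl]-5-hydroxy-6-[3-methyl-3-(triethylsilyloxy)butyl]-7-(triisopropylsilyloxy)-4H-chromen-4-one | CC(C)(CCc1c(O[Si](C(C)C)(C(C)C)C(C)C)cc2occ(-c3ccc(OCc4ccccc4)cc3OCc3ccccc3)c(=O)c2c1O)O[Si](CC)(CC)CC | intermediate
19 | 3-[2,4-bis(benzyloxy)phenyl]-5,7-dihydroxy-6-(3-hydroxy-3-methylbutyl)-4H-chromen-4-one | CC(C)(O)CCc1c(O)cc2occ(-c3ccc(OCc4ccccc4)cc3OCc3ccccc3)c(=O)c2c1O | intermediate
20 | luteone hydrate, 3-(2,4-dihydroxyphenyl)-5,7-dihydroxy-6-(3-hydroxy-3-methylbutyl)-4H-chromen-4-one | CC(C)(O)CCc1c(O)cc2occ(-c3ccc(O)cc3O)c(=O)c2c1O | target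

**Step count**
Total: 10 steps. Longest linear sequence: 7 steps (steps 1, 2, 3, 4, 8, 9, 10); the alkyne branch (steps 5, 6, 7) joins at step 8.

**Steps most likely to fail**

Step 8. The cross-conjugated pyranone, or the isoflavone once formed, may undergo its own photochemistry (skeletal rearrangement, or cycloaddition with the alkyne) faster than the Wolff shift, so that ketene 14 is never formed cleanly. The fallback generates the same ketene without light and sets out from 7. A silver-catalysed Wolff rearrangement in the dark (PhCO2Ag, Et3N, THF/H2O) traps ketene 14 with water as 2-{5-[2,4-bis(benzyloxy)phenyl]-4-oxo-4H-pyran-2-yl}acetic acid F1. Oxalyl chloride with catalytic DMF converts this to 2-{5-[2,4-bis(benzyloxy)phenyl]-4-oxo-4H-pyran-2-yl}acetyl chloride F2. Slow addition of Et3N to F2 and siloxyalkyne 13 in toluene dehydrochlorinates F2 to ketene 14, which is where the fallback rejoins the route; [2+2] cycloaddition to 15 and heating at 80 °C then lead through 16 and 17 to 18. Ketenes made from acid chlorides and triethylamine are known to combine with siloxyalkynes to give cyclobutenones and resorcinol silyl ethers.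

Step 4. Diazomethane may add as a 1,3-dipole across the doubly acyl-activated C2=C3 bond of the pyranone, or the HCl set free may convert the diazo ketone into a chloromethyl ketone. The fallback avoids diazomethane by a detrifluoroacetylative diazo transfer and sets out from acid chloride 6. Pd-catalysed coupling with Me4Sn (BnPdCl(PPh3)2, 65 °C) should give 2-acetyl-5-[2,4-bis(benzyloxy)phenyl]-4H-pyran-4-one F3. Its lithium enolate (LiHMDS, THF, −78 °C) is acylated with 2,2,2-trifluoroethyl trifluoroacetate to 1-{5-[2,4-bis(benzyloxy)phenyl]-4-oxo-4H-pyran-2-yl}-4,4,4-trifluorobutane-1,3-dione F4. Treatment of F4 with MsN3, Et3N and water in MeCN transfers the diazo group with loss of the trifluoroacetyl group and returns to the route at 7.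

Step 7. Oxygen transfer to the acetylide may be incomplete, the ynolate may be silylated on carbon to give a silylketene, or the siloxyalkyne may hydrolyse on silica. The fallback reaches the ynolate by a Kowalski-type carbenoid 1,2-shift instead of acetylide oxidation and sets out from 10. Oxidative dibromination of the terminal alkyne (NBS, aqueous acetone) should give 1,1-dibromo-5-methyl-5-(triethylsilyloxy)hexan-2-one F5. LiHMDS converts it into lithium 1,1-dibromo-5-methyl-5-(triethylsilyloxy)hex-1-en-2-olate F6. Bromine–lithium exchange with n-BuLi at −78 °C gives lithium 1-bromo-1-lithio-5-methyl-5-(triethylsilyloxy)hex-1-en-2-olate F7. On warming, F7 loses LiBr with 1,2-shift of the alkyl group and returns to the route at lithium ynolate 12, which is silylated with TIPSOTf to 13 as in step 7.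

**Further compounds**
F1 | step 8 | 2-{5-[2,4-bis(benzyloxy)phenyl]-4-oxo-4H-pyran-2-yl}acetic acid | OC(=O)Cc1cc(=O)c(-c2ccc(OCc3ccccc3)cc2OCc2ccccc2)co1
F2 | step 8 | 2-{5-[2,4-bis(benzyloxy)phenyl]-4-oxo-4H-pyran-2-yl}acetyl chloride | ClC(=O)Cc1cc(=O)c(-c2ccc(OCc3ccccc3)cc2OCc2ccccc2)co1
F3 | step 4 | 2-acetyl-5-[2,4-bis(benzyloxy)phenyl]-4H-pyran-4-one | CC(=O)c1cc(=O)c(-c2ccc(OCc3ccccc3)cc2OCc2ccccc2)co1
F4 | step 4 | 1-{5-[2,4-bis(benzyloxy)phenyl]-4-oxo-4H-pyran-2-yl}-4,4,4-trifluorobutane-1,3-dione | O=C(CC(=O)C(F)(F)F)c1cc(=O)c(-c2ccc(OCc3ccccc3)cc2OCc2ccccc2)co1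
F5 | step 7 | 1,1-dibromo-5-methyl-5-(triethylsilyloxy)hexan-2-one | BrC(Br)C(=O)CCC(C)(C)O[Si](CC)(CC)CC
F6 | step 7 | lithium 1,1-dibromo-5-methyl-5-(triethylsilyloxy)hex-1-en-2-olate | [Li]OC(=C(Br)Br)CCC(C)(C)O[Si](CC)(CC)CC
F7 | step 7 | lithium 1-bromo-1-lithio-5-methyl-5-(triethylsilyloxy)hex-1-en-2-olate | [Li]OC(=C([Li])Br)CCC(C)(C)O[Si](CC)(CC)CC
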